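**Plan**
Retrosynthesis: cut the C3–O caffeoyl ester, then the ring A bond C4–C5, then C1–C2 (aldol, with the C3 carbonyl), then C10–C1 / C10–CH3 and C7–i-Pr on a ring B ketone, back to a 4-silyloxycyclohexenone.
Forward: ring B is bought and decorated, the C1–C4(≡C15) chain is grown on C10, and ring A closes last by a deoxygenative 6-exo-dig radical cyclisation of a C5 radical onto the C4≡C15 alkyne, which also leaves the exocyclic methylene.
Enabling feature: the exocyclic C4=C15 methylene sits on the carbon next to the C5 ring-fusion methine, and every other substituent (C1–O, C3–O on ring A; C7 i-Pr, C8–O on ring B) is equatorial with the C10 methyl axial, so only a chair–chair, trans-fused transition state is open.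
Stereochemistry: C8 from the starting enone; C7 by anti cuprate addition; C10 by axial methylation; a temporary 5β-oxygen (hydride anti to the C10 methyl) relays C1 through a chelation-controlled aldol and then serves as the radical leaving group; C3 by syn-1,3-reduction; C5 in the ring closure.

Key step: step 13

Remark: enone 1 is taken as a purchasable enantiopure building block; eudesmane numbering (C1–C15) is used for all intermediates, α/β referring to the drawing with the C10 methyl β.

Step 1
Reactants: 1 (S)-4-(tert-butyldimethylsilyloxy)cyclohex-2-en-1-one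
Product: 3 (3R,4S)-4-(tert-butyldimethylsilyloxy)-3-isopropylcyclohexan-1-one, via trimethylsilyl enol ether 2 (not isolated)
Conditions: i-PrMgCl, CuBr·SMe2 (10 mol %), TMSCl, THF, −78 °C; then K2CO3, MeOH, 0 °C
Reagents that add atoms: isopropylmagnesium chloride, CC(C)[Mg]Cl
Why: Copper-catalysed conjugate addition of the Grignard reagent to a 4-silyloxycyclohexenone should occur anti to the γ-silyloxy group, which sets C7 trans to the C8 oxygen.

Step 2
Reactants: 3 (3R,4S)-4-(tert-butyldimethylsilyloxy)-3-isopropylcyclohexan-1-one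
Product: 5 methyl (1R,4R,5S)-5-(tert-butyldimethylsilyloxy)-4-isopropyl-1-methyl-2-oxocyclohexane-1-carboxylate, via sodium enolate 4 (not isolated)
Conditions: NaH, (MeO)2CO, THF, reflux; then MeI, 0 °C → rt
Reagents that add atoms: dimethyl carbonate, COC(=O)OC; iodomethane, CI
Why: Claisen-type C-acylation should take the less hindered α-carbon (C10, remote from the isopropyl group), and C-methylation of the β-keto ester enolate should follow the axial trajectory on the ring locked by the equatorial isopropyl and silyloxy groups, which places the C10 methyl β (axial) and the ester carbon (C1) equatorial.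

Step 3
Reactants: 5 methyl (1R,4R,5S)-5-(tert-butyldimethylsilyloxy)-4-isopropyl-1-methyl-2-oxocyclohexane-1-carboxylate
Product: 6 (1R,2S,4S,5R)-4-(tert-butyldimethylsilyloxy)-2-(hydroxymethyl)-5-isopropyl-2-methylcyclohexan-1-ol
Conditions: LiAlH4, THF, 0 °C → rt
Reagents that add atoms: none
Why: Hydride reduction of ester and ketone, in which the ketone should be attacked axially, anti to the axial C10 methyl, to give the equatorial 5β-alcohol (the sense known for ketones flanking an angular methyl group).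

Step 4
Reactants: 6 (1R,2S,4S,5R)-4-(tert-butyldimethylsilyloxy)-2-(hydroxymethyl)-5-isopropyl-2-methylcyclohexan-1-ol
Product: 7 4-methoxybenzylidene acetal of 6 (trans-fused 1,3-dioxane over O1 and O5; aryl equatorial)
Conditions: 4-MeOC6H4CH(OMe)2, PPTS (cat.), CH2Cl2, rt
Reagents that add atoms: 4-methoxybenzaldehyde dimethyl acetal, COc1ccc(C(OC)OC)cc1
Why: Acid-catalysed transacetalisation of the 1,3-diol should give the trans-fused dioxane with the aryl group equatorial under thermodynamic control.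

Step 5
Reactants: 7 4-methoxybenzylidene acetal of 6
Product: 8 ring B primary alcohol [C10: CH2OH (α) and CH3 (β); 5β-O-PMB; 7β-i-Pr; 8α-OTBS]
Conditions: i-Bu2AlH, CH2Cl2, −78 → 0 °C
Reagents that add atoms: none
Why: Reductive acetal opening should proceed through aluminium coordination at the less hindered primary oxygen, which leaves the 4-methoxybenzyl ether on the secondary C5 oxygen and frees the C1 alcohol.

Step 6
Reactants: 8 ring B primary alcohol (5β-O-PMB)
Product: 9 ring B aldehyde [C10: CHO (C1, α) and CH3 (β); 5β-O-PMB; 7β-i-Pr; 8α-OTBS]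
Conditions: Dess–Martin periodinane, NaHCO3, CH2Cl2, rt
Reagents that add atoms: none
Why: Dess–Martin oxidation of the neopentyl primary alcohol gives the non-enolisable aldehyde without touching the silyl or benzyl ethers.

Step 7
Reactants: 10 4-(trimethylsilyl)but-3-yn-2-one
Product: 11 trimethyl{[4-(trimethylsilyl)but-1-en-3-yn-2-yl]oxy}silane
Conditions: LiN(i-Pr)2, THF, −78 °C; TMSCl
Reagents that add atoms: chlorotrimethylsilane, C[Si](C)(C)Cl
Why: Kinetic deprotonation of the methyl ketone and O-silylation give the enol silane needed for the Mukaiyama aldol reaction.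

Step 8
Reactants: 9 ring B aldehyde; 11 trimethyl{[4-(trimethylsilyl)but-1-en-3-yn-2-yl]oxy}silane
Product: 12 (1R)-β-hydroxy ynone [C10–C1H(OH)–C2H2–C3(=O)–C4≡C15–SiMe3 on the ring B unit of 9]
Conditions: MgBr2·OEt2, CH2Cl2, −78 → −20 °C; aqueous citric acid work-up
Reagents that add atoms: none
Why: Chelation-controlled Mukaiyama aldol addition in which MgBr2 should bridge the aldehyde oxygen and the 5β-ether oxygen in a chelate trans-fused to ring B, so that attack anti to the axial C10 methyl (the 1,3-anti sense also predicted by the open Felkin–Evans model) sets C1 as R.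

Step 9
Reactants: 12 (1R)-β-hydroxy ynone
Product: 14 (1R,3S)-1,3-diol with terminal alkyne [C1H(OH)–C2H2–C3H(OH)–C4≡C15H], via C-silylated diol 13 (not isolated)
Conditions: Et2BOMe, NaBH4, THF/MeOH, −78 °C; AcOH, MeOH (co-evaporation); then K2CO3, MeOH, rt
Reagents that add atoms: none
Why: Narasaka–Prasad reduction through the six-membered diethylboron chelate delivers hydride to give the syn-1,3-diol (C3 S), and methanolic K2CO3 then removes the alkyne C-silyl group.

Step 10
Reactants: 14 (1R,3S)-1,3-diol with terminal alkyne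
Product: 16 3-O-triethylsilyl 1-O-tert-butyldimethylsilyl ether of 14, via 3-O-TES ether 15 (not isolated)
Conditions: TESCl, imidazole, CH2Cl2, −40 °C; then TBSOTf, 2,6-lutidine, −40 → 0 °C
Reagents that add atoms: chlorotriethylsilane, CC[Si](CC)(CC)Cl; tert-butyldimethylsilyl trifluoromethanesulfonate, CC(C)(C)[Si](C)(C)OS(=O)(=O)C(F)(F)F
Why: The unhindered propargylic C3 hydroxyl should be silylated first by TESCl, after which the neopentyl-type C1 hydroxyl is capped by the more reactive TBSOTf, so that C3 can later be unmasked alone.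

Step 11
Reactants: 16 3-O-TES 1-O-TBS ether (5β-O-PMB)
Product: 17 C5 alcohol (5β-OH; 1-O-TBS, 3-O-TES, 8α-OTBS, terminal alkyne)
Conditions: DDQ, CH2Cl2/pH 7 buffer, 0 °C
Reagents that add atoms: none
Why: Oxidative cleavage of the 4-methoxybenzyl ether by DDQ frees only the C5 hydroxyl, the silyl ethers and the alkyne being inert under buffered conditions.

Step 12
Reactants: 17 C5 alcohol
Product: 18 C5 O-phenyl thionocarbonate of 17
Conditions: PhOC(S)Cl, pyridine, DMAP, CH2Cl2, rt → 40 °C
Reagents that add atoms: O-phenyl carbonochloridothioate (phenyl chlorothionoformate), S=C(Cl)Oc1ccccc1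
Why: Acylation under neutral conditions gives the Barton–McCombie radical precursor and avoids an alkoxide that could trigger 1,3-silyl migration from O1.

Step 13
Reactants: 18 C5 O-phenyl thionocarbonate
Product: 19 (1R,3S,5S,7R,8S,10R)-1,8-bis(tert-butyldimethylsilyloxy)-3-(triethylsilyloxy)eudesm-4(15)-ene
Conditions: Bu3SnH (syringe pump), AIBN, PhMe, 90 °C, high dilution
Reagents that add atoms: none
Why: Barton–McCombie-type deoxygenative radical cyclisation: Bu3Sn• adds to the thiocarbonyl group and β-scission gives the secondary C5 radical, which adds to the internal carbon (C4) of the terminal alkyne, and the σ-vinyl radical at C15 abstracts hydrogen from Bu3SnH to leave the exocyclic methylene. The closest known reaction type is the tin hydride mediated cyclisation of hept-6-ynyl radicals generated from xanthates or thionocarbonates of secondary alcohols. Ring A is closed in the 6-exo-dig mode. The only new stereocentre, C5, is controlled by the chair–chair transition state: ring B is locked by its equatorial isopropyl and silyloxy groups with the C10 methyl axial, and the forming ring A can keep both the C1 and C3 silyloxy groups equatorial only if C4 bonds to C5 equatorially, which gives the trans ring fusion (5α-H). The step needs cyclisation to outrun direct reduction of the C5 radical, 1,5-hydrogen transfer and tin addition to the alkyne; slow addition of the hydride at high dilution, the fast reaction of tin radicals at C=S and the quaternary C10 next to the radical centre should secure this, and the terminal alkyne favours 6-exo over 7-endo attack.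

Step 14
Reactants: 19 (1R,3S,5S,7R,8S,10R)-1,8-bis(tert-butyldimethylsilyloxy)-3-(triethylsilyloxy)eudesm-4(15)-ene
Product: 20 (1R,3S,5S,7R,8S,10R)-1,8-bis(tert-butyldimethylsilyloxy)eudesm-4(15)-en-3-ol
Conditions: PPTS, MeOH/CH2Cl2, 0 °C
Reagents that add atoms: none
Why: Mild acid methanolysis should remove the triethylsilyl ether selectively in the presence of the two hindered secondary TBS ethers.

Step 15
Reactants: 21 caffeic acid [(E)-3-(3,4-dihydroxyphenyl)acrylic acid]
Product: 23 (E)-3-[3,4-bis(tert-butyldimethylsilyloxy)phenyl]acrylic acid, via tris-silyl derivative 22 (not isolated)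
Conditions: TBSCl, imidazole, DMF, rt; then AcOH, THF/H2O, rt
Reagents that add atoms: tert-butyl(chloro)dimethylsilane, CC(C)(C)[Si](C)(C)Cl
Why: Persilylation followed by mild hydrolysis of the labile silyl ester gives the catechol-protected acid.

Step 16
Reactants: 20 (1R,3S,5S,7R,8S,10R)-1,8-bis(tert-butyldimethylsilyloxy)eudesm-4(15)-en-3-ol; 23 (E)-3-[3,4-bis(tert-butyldimethylsilyloxy)phenyl]acrylic acid
Product: 24 (1R,3S,5S,7R,8S,10R)-1,8-bis(tert-butyldimethylsilyloxy)eudesm-4(15)-en-3-yl (E)-3-[3,4-bis(tert-butyldimethylsilyloxy)phenyl]acrylate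
Conditions: EDC·HCl, DMAP, CH2Cl2, 0 °C → rt
Reagents that add atoms: none
Why: Carbodiimide (Steglich-type) esterification of the equatorial allylic C3 alcohol, the only free hydroxyl, installs the caffeoyl unit without isomerising the (E)-alkene.

Step 17
Reactants: 24 fully silylated ester
Product: 25 (1R,3S,5S,7R,8S,10R)-1,8-dihydroxyeudesm-4(15)-en-3-yl (E)-3-(3,4-dihydroxyphenyl)acrylate (CNP0264533.1)
Conditions: HF·pyridine, THF/pyridine, 0 °C → rt
Reagents that add atoms: none
Why: Fluoride cleavage of the two alkyl and two aryl TBS ethers under weakly acidic conditions should liberate the target without acyl migration from O3 to O1.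

**Compound list**
1 | (S)-4-(tert-butyldimethylsilyloxy)cyclohex-2-en-1-one | O=C1C=C[C@@H](O[Si](C)(C)C(C)(C)C)CC1 | starting material
2 | trimethylsilyl enol ether of 3 (C5–OSiMe3, C5=C6; 7β-i-Pr, 8α-OTBS) | C[Si](C)(C)OC1=C[C@H](C(C)C)[C@@H](O[Si](C)(C)C(C)(C)C)CC1 | intermediate
3 | (3R,4S)-4-(tert-butyldimethylsilyloxy)-3-isopropylcyclohexan-1-one | O=C1C[C@H](C(C)C)[C@@H](O[Si](C)(C)C(C)(C)C)CC1 | intermediate
4 | sodium enolate of methyl (4R,5S)-5-(tert-butyldimethylsilyloxy)-4-isopropyl-2-oxocyclohexane-1-carboxylate | COC(=O)C1=C([O-])C[C@H](C(C)C)[C@@H](O[Si](C)(C)C(C)(C)C)C1.[Na+] | intermediate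
5 | methyl (1R,4R,5S)-5-(tert-butyldimethylsilyloxy)-4-isopropyl-1-methyl-2-oxocyclohexane-1-carboxylate (10β-CH3, ester α) | COC(=O)[C@@]1(C)C(=O)C[C@H](C(C)C)[C@@H](O[Si](C)(C)C(C)(C)C)C1 | intermediate
6 | (1R,2S,4S,5R)-4-(tert-butyldimethylsilyloxy)-2-(hydroxymethyl)-5-isopropyl-2-methylcyclohexan-1-ol (5β-OH) | OC[C@@]1(C)[C@H](O)C[C@H](C(C)C)[C@@H](O[Si](C)(C)C(C)(C)C)C1 | intermediate
7 | 4-methoxybenzylidene acetal of 6 (trans-fused 1,3-dioxane over O1/O5, aryl equatorial) | COc1ccc(cc1)[C@H]2OC[C@]3(C)C[C@H](O[Si](C)(C)C(C)(C)C)[C@@H](C(C)C)C[C@H]3O2 | intermediate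
8 | ring B primary alcohol: C10 carries CH2OH (α) and CH3 (β); 5β-O-(4-methoxybenzyl); 7β-isopropyl; 8α-OTBS | OC[C@@]1(C)[C@H](OCc2ccc(OC)cc2)C[C@H](C(C)C)[C@@H](O[Si](C)(C)C(C)(C)C)C1 | intermediate
9 | ring B aldehyde: C10 carries CHO (C1, α) and CH3 (β); 5β-O-(4-methoxybenzyl); 7β-isopropyl; 8α-OTBS | O=C[C@@]1(C)[C@H](OCc2ccc(OC)cc2)C[C@H](C(C)C)[C@@H](O[Si](C)(C)C(C)(C)C)C1 | intermediate
10 | 4-(trimethylsilyl)but-3-yn-2-one | CC(=O)C#C[Si](C)(C)C | starting material
11 | trimethyl{[4-(trimethylsilyl)but-1-en-3-yn-2-yl]oxy}silane | C=C(O[Si](C)(C)C)C#C[Si](C)(C)C | intermediate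
12 | (1R)-1-hydroxy-5-(trimethylsilyl)pent-4-yn-3-one attached through C1 to C10 of the ring B unit of 9 | C[Si](C)(C)C#CC(=O)C[C@@H](O)[C@@]1(C)[C@H](OCc2ccc(OC)cc2)C[C@H](C(C)C)[C@@H](O[Si](C)(C)C(C)(C)C)C1 | intermediate
13 | (1R,3S)-5-(trimethylsilyl)pent-4-yne-1,3-diol on the same ring B unit (syn-diol) | C[Si](C)(C)C#C[C@@H](O)C[C@@H](O)[C@@]1(C)[C@H](OCc2ccc(OC)cc2)C[C@H](C(C)C)[C@@H](O[Si](C)(C)C(C)(C)C)C1 | intermediate
14 | (1R,3S)-pent-4-yne-1,3-diol on the same ring B unit (terminal alkyne) | C#C[C@@H](O)C[C@@H](O)[C@@]1(C)[C@H](OCc2ccc(OC)cc2)C[C@H](C(C)C)[C@@H](O[Si](C)(C)C(C)(C)C)C1 | intermediate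
15 | 3-O-triethylsilyl ether of 14 | C#C[C@@H](O[Si](CC)(CC)CC)C[C@@H](O)[C@@]1(C)[C@H](OCc2ccc(OC)cc2)C[C@H](C(C)C)[C@@H](O[Si](C)(C)C(C)(C)C)C1 | intermediate
16 | 3-O-triethylsilyl 1-O-tert-butyldimethylsilyl ether of 14 | C#C[C@@H](O[Si](CC)(CC)CC)C[C@@H](O[Si](C)(C)C(C)(C)C)[C@@]1(C)[C@H](OCc2ccc(OC)cc2)C[C@H](C(C)C)[C@@H](O[Si](C)(C)C(C)(C)C)C1 | intermediate
17 | C5 alcohol (5β-OH) obtained from 16 by loss of the 4-methoxybenzyl group | C#C[C@@H](O[Si](CC)(CC)CC)C[C@@H](O[Si](C)(C)C(C)(C)C)[C@@]1(C)[C@H](O)C[C@H](C(C)C)[C@@H](O[Si](C)(C)C(C)(C)C)C1 | intermediate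
18 | C5 O-phenyl thionocarbonate of 17 | C#C[C@@H](O[Si](CC)(CC)CC)C[C@@H](O[Si](C)(C)C(C)(C)C)[C@@]1(C)[C@H](OC(=S)Oc2ccccc2)C[C@H](C(C)C)[C@@H](O[Si](C)(C)C(C)(C)C)C1 | intermediate
19 | (1R,3S,5S,7R,8S,10R)-1,8-bis(tert-butyldimethylsilyloxy)-3-(triethylsilyloxy)eudesm-4(15)-ene | C=C1[C@@H](O[Si](CC)(CC)CC)C[C@@H](O[Si](C)(C)C(C)(C)C)[C@]2(C)C[C@H](O[Si](C)(C)C(C)(C)C)[C@@H](C(C)C)C[C@@H]12 | intermediate
20 | (1R,3S,5S,7R,8S,10R)-1,8-bis(tert-butyldimethylsilyloxy)eudesm-4(15)-en-3-ol | C=C1[C@@H](O)C[C@@H](O[Si](C)(C)C(C)(C)C)[C@]2(C)C[C@H](O[Si](C)(C)C(C)(C)C)[C@@H](C(C)C)C[C@@H]12 | intermediate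
21 | caffeic acid, (E)-3-(3,4-dihydroxyphenyl)acrylic acid | OC(=O)/C=C/c1ccc(O)c(O)c1 | starting material
22 | tert-butyldimethylsilyl (E)-3-[3,4-bis(tert-butyldimethylsilyloxy)phenyl]acrylate | CC(C)(C)[Si](C)(C)OC(=O)/C=C/c1ccc(O[Si](C)(C)C(C)(C)C)c(O[Si](C)(C)C(C)(C)C)c1 | intermediate
23 | (E)-3-[3,4-bis(tert-butyldimethylsilyloxy)phenyl]acrylic acid | OC(=O)/C=C/c1ccc(O[Si](C)(C)C(C)(C)C)c(O[Si](C)(C)C(C)(C)C)c1 | intermediate
24 | (1R,3S,5S,7R,8S,10R)-1,8-bis(tert-butyldimethylsilyloxy)eudesm-4(15)-en-3-yl (E)-3-[3,4-bis(tert-butyldimethylsilyloxy)phenyl]acrylate | C=C1[C@@H](OC(=O)/C=C/c2ccc(O[Si](C)(C)C(C)(C)C)c(O[Si](C)(C)C(C)(C)C)c2)C[C@@H](O[Si](C)(C)C(C)(C)C)[C@]2(C)C[C@H](O[Si](C)(C)C(C)(C)C)[C@@H](C(C)C)C[C@@H]12 | intermediate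
25 | (1R,3S,5S,7R,8S,10R)-1,8-dihydroxyeudesm-4(15)-en-3-yl (E)-3-(3,4-dihydroxyphenyl)acrylate | C=C1[C@@H](OC(=O)/C=C/c2ccc(O)c(O)c2)C[C@@H](O)[C@]2(C)C[C@H](O)[C@@H](C(C)C)C[C@@H]12 | target

**Step count**
Total: 17 steps. Longest linear sequence: 15 steps (steps 1–6, 8–14, 16, 17); steps 7 and 15 are side branches.

**Steps most likely to fail**
Step 13: the slow 6-exo-dig closure may lose out to premature hydrogen transfer to the C5 radical or to 1,5-hydrogen transfer from C3–H.

Step 2: the methylation may show poor facial selectivity (equatorial attack) or competing O-methylation. The fallback sets out from ketone 3. Carbomethoxylation alone (NaH, (MeO)2CO, acidic work-up) gives the β-keto ester F1. Reduction with LiBH(s-Bu)3 from the equatorial direction should give the cis-β-hydroxy ester F2 with an axial 5α-hydroxyl. Fráter–Seebach alkylation of its dianion (LiN(i-Pr)2, 2.2 equiv, then MeI), in which the methyl group enters anti to the axial alkoxide and therefore axially, should give the methylated hydroxy ester F3. Dess–Martin oxidation comes back to the route at 5.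

Step 8: the aldol addition may suffer incomplete chelation and hence poor facial selectivity at C1, or retro-aldol loss of the adduct. The fallback replaces substrate control by reagent control and sets out from aldehyde 9. Brown allylation with (+)-Ipc2B(allyl), the reagent enantiomer chosen for the (1R)-carbinol, should give the homoallylic alcohol F4. Oxidative cleavage of the vinyl group (OsO4 cat., NaIO4, 2,6-lutidine) gives the β-hydroxy aldehyde F5. Addition of excess LiC≡CSiMe3 gives the propargylic diol F6 as a C3 epimer mixture of no consequence. Selective MnO2 oxidation of the propargylic hydroxyl comes back to the route at 12.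

Further compounds
F1 | step 2 | methyl (4R,5S)-5-(tert-butyldimethylsilyloxy)-4-isopropyl-2-oxocyclohexane-1-carboxylate (keto–enol mixture, C1 epimerisable) | COC(=O)C1C(=O)C[C@H](C(C)C)[C@@H](O[Si](C)(C)C(C)(C)C)C1
F2 | step 2 | cis-β-hydroxy ester from F1 (5α-OH axial, ester equatorial, C10–H β) | COC(=O)[C@H]1[C@@H](O)C[C@H](C(C)C)[C@@H](O[Si](C)(C)C(C)(C)C)C1
F3 | step 2 | C10-methylated β-hydroxy ester (10β-CH3, ester α, 5α-OH) | COC(=O)[C@@]1(C)[C@@H](O)C[C@H](C(C)C)[C@@H](O[Si](C)(C)C(C)(C)C)C1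
F4 | step 8 | (1R)-homoallylic alcohol from allylation of 9 [C10–C1H(OH)–CH2–CH=CH2] | C=CC[C@@H](O)[C@@]1(C)[C@H](OCc2ccc(OC)cc2)C[C@H](C(C)C)[C@@H](O[Si](C)(C)C(C)(C)C)C1
F5 | step 8 | (1R)-β-hydroxy aldehyde [C10–C1H(OH)–C2H2–C3HO] | O=CC[C@@H](O)[C@@]1(C)[C@H](OCc2ccc(OC)cc2)C[C@H](C(C)C)[C@@H](O[Si](C)(C)C(C)(C)C)C1
F6 | step 8 | (1R)-5-(trimethylsilyl)pent-4-yne-1,3-diol on the ring B unit of 9 (C3 epimer mixture) | C[Si](C)(C)C#CC(O)C[C@@H](O)[C@@]1(C)[C@H](OCc2ccc(OC)cc2)C[C@H](C(C)C)[C@@H](O[Si](C)(C)C(C)(C)C)C1
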